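## The problem

The target 39 is the C20 gibberellin listed as number 65 of the gibberellin A series: a 7,19-diacid with a C20 aldehyde, a 16-methylene and a 15β-hydroxyl. Cyclohexane ring A is trans-fused to cyclopentane ring B, ring B is cis-fused through C8–C9 to ring C, and rings C and D share C8, C13 and C14 in a bicyclo[3.2.1]octane. Eight stereocentres must be set (C4, C5, C6, C8, C9, C10, C13, C15), three of them quaternary (C4, C8, C10), and the axial C19 acid and the axial C20 aldehyde stand 1,3 to each other on ring A. Control can be relayed: C10 fixes C5 through a sigmatropic shift, C5 and C10 fix C4 in an enolate alkylation, C5, C6 and C10 together steer C8, C9 and C13 in a cycloaddition, and C15 comes last, from the finished cage. Several groups are fragile: a free C20 alcohol would lactonise onto C19, so C20 has to travel at the aldehyde level in masked form; C6 is epimerisable next to its ester; the C19 ester is very hindered; and the allylic 15-ol with its exocyclic alkene does not tolerate strong acid. The feature that opens the structure is C8: it joins rings B, C and D and bears C15, so a C8=C14 alkene with C15 as a formyl group is a 2-substituted acrolein. Ring C is then a Diels–Alder cyclohexene, ring B (C5–C6–C8–C9–C10) is the tether ring of a 1,3,8-nonatriene, and an alkyne on C13, cis to C15, can close ring D onto the same aldehyde.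

## Retrosynthesis

Gibberellane numbering (C1 to C20) is used for every intermediate.

**End game, 39 ⇐ 38 ⇐ 37.** No skeletal bond is cut. The C20 aldehyde is traced to a 1,3-dioxolane and the two acids to methyl esters. The acetal is chosen over a protected C20 alcohol because the alcohol would close the 19,20-lactone as soon as it is freed. The esters go first, by thiolate attack at the methyl groups, which is indifferent to the hindrance at C19. The acetal goes last, because a free aldehyde would not survive the thiolate.

**Ring D, 37 ⇐ 36 ⇐ 35 ⇐ 34.** The C15–C16 bond is cut. Allylic oxidation of a 15-unsubstituted 16-ene would deliver oxygen from the exo face and give the 15α epimer. A reductive aldehyde–alkyne cyclisation instead uses the formyl group that activated the dienophile, and builds the methylene and the carbinol in one step. The precursor 34 is a tricyclic ynal. The forward step must form the five-membered ring, add C15 and H cis across the alkyne, and place oxygen endo. The alkyne keeps a benzyldimethylsilyl group so that C16=C17 is trisubstituted while C11=C12 is reduced (35 to 36). Fluoride then removes this silyl group together with the silyl ether (36 to 37).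

**Rings B and C, 34 ⇐ 33 (key step).** C8–C9 and C13–C14 are cut together. Cutting ring B alone (aldol or alkylation at C8) would leave the quaternary centre and ring C to separate operations. The double cut removes two rings and three stereocentres, and leaves the monocyclic triene 33. The forward reaction must be tether-endo and formyl-exo on one diene face, with a (9E,12Z)-diene.

**The dienophile, 33 ⇐ 31 ⇐ 30.** The C8=C14 bond is cut back to an aldehyde that is α-methylenated. The acrolein is made immediately before use because it polymerises. The aldehyde 31 comes from the dimethyl acetal 30, which must be hydrolysed in the presence of the more hindered cyclic acetal at C20.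

**The dienyne, 30 ⇐ 22 + 27.** The sp2–sp2 bond C11–C12 is cut. A Wittig reaction at C9 with an enyne ylide would leave both alkene geometries uncertain. Here the (9E) geometry comes from syn hydrozirconation of the alkyne 22, and the (12Z) geometry is bought with the chloroenyne 27, made from 25 and cis-dichloroethene 26; 25 comes from 23 and 24. The alkyne 22 goes back by one-carbon homologation to the aldehyde 21, the alcohol 20 and the protected ether 19.

**C4, 19 ⇐ 17 ⇐ 16.** The C4–C18 bond is cut. The quaternary centre is made by methylation of the C4 ester enolate. The electrophile enters trans to the C5 side chain and anti to the axial C20 acetal, which is the resin-acid pattern of an axial ester. The step is run while C7 is still a carboxylate, so that only C4–H is removed. The saturated ester 17 comes from the enoate 16 by conjugate reduction.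

**C5–C6, 16 ⇐ 13 ⇐ 10 + 12.** The C5–C6 bond is cut by an Ireland–Claisen transform. Conjugate addition to a ring A enone would face an uncertain choice of face next to a quaternary carbon and would leave a ketone to remove. The rearrangement transfers the C3 configuration to C5 suprafacially and sets C6 through the ketene acetal geometry. It also turns the C3 oxygen into the C7 carboxylate, so ring A never needs deoxygenation. The precursor 13 is the ester of the allylic alcohol 10 with the four-carbon acid 12, which is made from the ester 11.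

**C19 and C3, 10 ⇐ 9 ⇐ 8 ⇐ 7 ⇐ 6.** The C4–C19 bond is cut (carbonylation of a vinyl iodide). The C3 carbinol comes from a reagent-controlled reduction of the iodoenone 8, which itself comes from the enone 7 and the aldehyde 6. Reagent control is needed because C10 is too remote to direct the hydride.

**Ring A, 6 ⇐ 3 + 4.** C1–C2 and C5–C10 are cut in a catalytic enantioselective Diels–Alder reaction. This creates C10 with its two one-carbon arms already distinct: the formyl group becomes C20 and the ether arm becomes C9. The acrolein 3 comes from the diol 1 through 2.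

## Roads not taken

Alternative 1: Ring A is cut last, at C1–C10 and C3–C4. The bis-enolate of the tricyclic 19,20-imide A2 would be alkylated twice by a three-carbon bis-electrophile to give A1.
- Merits: both quaternary carbons of ring A and the cis relation of C19 and C20 arise in one flask. The bridge must form anti to the C6 substituent, which is the natural sense. The long ring A sequence of the chosen plan (steps 3 to 12) is avoided; in this respect the alternative is better.
- Weak points: A2 already contains rings B, C and D with C6, C8, C9, C13 and C15 in place, so the cage problem is only moved upstream. The second alkylation closes a ring at a neopentyl-type enolate and competes with elimination. Afterwards the two imide carbonyls, both on quaternary carbons, must be told apart: one becomes an aldehyde and the other an acid. Opening an N-benzyl imide is harsh for a 15-oxygenated 16-ene.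
- Comparison: the chosen plan is longer in ring A, but C19 and C20 are different functional groups from step 4 onward.

Alternative 2: Rings B and D are cut together, at C9–C10 and C8–C15. A Lewis acid would turn the bis(cyclohexenyl) ketone A4 into a pentadienyl cation, and after 4π closure the oxyallyl cation would be trapped at C8 by the allylsilane to give A3.
- Merits: the most convergent of the four plans. Two rings, the C8 quaternary centre and the 16-methylene arise in one step from a ketone assembled from a ring A and a ring C fragment. No (Z)-diene is involved. In skeletal step count it is better than the chosen plan.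
- Weak points: the closure makes C10 from a fully substituted alkene terminus, which is slow. Its sense of rotation must be dictated by remote centres (C4 or C13). C5 is set afterwards by protonation. The product has a C6 ketone in place of the C7 carboxyl and no oxygen at C15. It would need a one-carbon homologation at a hindered ketone with control of C6, and then an allylic oxidation that gives 15α and has to be corrected.
- Comparison: the chosen plan brings C7 and C15 in at the right oxidation level and relays every centre through a cyclic transition state.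

Alternative 3: Ring B and C10 are made by light. The dioxinone alkene C6=C20 of A6, tethered through C8–C9 to the ring A alkene, would add in the crossed sense (C5–C6 and C10–C20) to give A5. Retro-aldol opening of the C6–C20 bond then follows.
- Merits: C20 appears as the aldehyde and C7 as the acid directly from the fragmentation, with no protecting group on C20. This is better than the chosen plan, which carries an acetal for twenty-two steps and ends with an acid hydrolysis. The two-atom tether favours the crossed mode.
- Weak points: A6 again needs rings C and D complete, including C8. The face of the ring A alkene, and with it H5 and the trans fusion of rings A and B, is not enforced by the tether. C6 is set by a late protonation. An advanced allylic silyl ether must survive irradiation.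
- Comparison: the chosen plan solves rings B and C together with C8, C9 and C13 in one thermal step from a monocycle, and pays for it with the acetal.

Key step: step 21

Assumption: in step 3 the (R,R)-diol is taken to shield the face that leads to (S)-6, as for simple 2-alkylacroleins; if the sense is the reverse, the (S,S)-diol is used and nothing else changes.

## Steps

Step 1
Reactants: 1 2-methylenepropane-1,3-diol
Product: 2 2-{[(4-methoxybenzyl)oxy]methyl}prop-2-en-1-ol
Conditions: NaH (1 equiv), THF, 0 °C; PMBCl, Bu4NI (cat.), rt; diol in threefold excess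
Reagents that add atoms: 4-methoxybenzyl chloride, COc1ccc(CCl)cc1
Why: Williamson ether synthesis on a symmetric diol; the excess of 1 keeps the bis-ether low and unreacted 1 is recovered.

Step 2
Reactants: 2 2-{[(4-methoxybenzyl)oxy]methyl}prop-2-en-1-ol
Product: 3 2-{[(4-methoxybenzyl)oxy]methyl}prop-2-enal
Conditions: MnO2, CH2Cl2, rt
Reagents that add atoms: none
Why: Selective oxidation of an allylic alcohol; the ether is untouched.

Step 3
Reactants: 3 2-{[(4-methoxybenzyl)oxy]methyl}prop-2-enal; 4 (E)-3-(tert-butyldimethylsilyloxy)-N,N-dimethylbuta-1,3-dien-1-amine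
Product: 6 (S)-1-{[(4-methoxybenzyl)oxy]methyl}-4-oxocyclohex-2-ene-1-carbaldehyde, via cycloadduct 5 (not isolated)
Conditions: (4R,5R)-2,2-dimethyl-α,α,α′,α′-tetra(1-naphthyl)-1,3-dioxolane-4,5-dimethanol (20 mol %), PhMe, −78 °C; then aq. HF, MeCN, 0 °C
Reagents that add atoms: none
Why: Hydrogen-bond-catalysed Diels–Alder reaction of a 1-amino-3-siloxydiene with a 2-substituted acrolein, in which the amino terminus bonds to the α-carbon. The diol blocks one face of the bound aldehyde and so sets C10; HF then removes the silyl group and eliminates the amine to give the enone. Enantioselectivity should be high but not complete, and step 6 removes the remainder.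

Step 4
Reactants: 6 (S)-1-{[(4-methoxybenzyl)oxy]methyl}-4-oxocyclohex-2-ene-1-carbaldehyde
Product: 7 (S)-4-(1,3-dioxolan-2-yl)-4-{[(4-methoxybenzyl)oxy]methyl}cyclohex-2-en-1-one
Conditions: (Me3SiOCH2)2, trimethylsilyl trifluoromethanesulfonate (5 mol %), CH2Cl2, −78 to −20 °C
Reagents that add atoms: 1,2-bis(trimethylsilyloxy)ethane, C[Si](C)(C)OCCO[Si](C)(C)C
Why: Silyl-transfer acetalisation, in which the aldehyde reacts far faster than the conjugated ketone; C20 is now masked at its final oxidation level.

Step 5
Reactants: 7 (S)-4-(1,3-dioxolan-2-yl)-4-{[(4-methoxybenzyl)oxy]methyl}cyclohex-2-en-1-one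
Product: 8 (S)-4-(1,3-dioxolan-2-yl)-2-iodo-4-{[(4-methoxybenzyl)oxy]methyl}cyclohex-2-en-1-one
Conditions: I2, pyridine, CH2Cl2, rt
Reagents that add atoms: iodine, II
Why: Pyridine-mediated α-iodination of an enone (conjugate addition, iodination, elimination), which is routine for 4,4-disubstituted cyclohexenones.

Step 6
Reactants: 8 (S)-4-(1,3-dioxolan-2-yl)-2-iodo-4-{[(4-methoxybenzyl)oxy]methyl}cyclohex-2-en-1-one
Product: 9 (1R,4S)-4-(1,3-dioxolan-2-yl)-2-iodo-4-{[(4-methoxybenzyl)oxy]methyl}cyclohex-2-en-1-ol
Conditions: (S)-1-methyl-3,3-diphenyltetrahydro-1H,3H-pyrrolo[1,2-c][1,3,2]oxazaborole (20 mol %), BH3·SMe2, THF, −30 °C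
Reagents that add atoms: none
Why: Corey–Bakshi–Shibata reduction with the iodoalkene as the large group gives the (R)-carbinol whatever the configuration at C10, so the hydroxyl is cis to the dioxolanyl group. The minor enantiomer of 8 becomes a diastereomer and is removed by chromatography, which raises the enantiomeric purity.

Step 7
Reactants: 9 (1R,4S)-4-(1,3-dioxolan-2-yl)-2-iodo-4-{[(4-methoxybenzyl)oxy]methyl}cyclohex-2-en-1-ol
Product: 10 methyl (3S,6R)-3-(1,3-dioxolan-2-yl)-6-hydroxy-3-{[(4-methoxybenzyl)oxy]methyl}cyclohex-1-ene-1-carboxylate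
Conditions: Pd(OAc)2 (5 mol %), PPh3 (10 mol %), CO (1 atm), MeOH, Et3N, DMF, 60 °C
Reagents that add atoms: carbon monoxide, [C-]#[O+]; methanol, CO
Why: Palladium-catalysed methoxycarbonylation of a vinyl iodide installs C19; the free allylic hydroxyl is tolerated because closure to a β-lactone is not competitive.

Step 8
Reactants: 11 methyl 4,4-dimethoxybutanoate
Product: 12 4,4-dimethoxybutanoic acid
Conditions: LiOH, THF/H2O, rt; then 1 M HCl to pH 4, 0 °C, used at once
Reagents that add atoms: lithium hydroxide, [Li+].[OH-]
Why: Ester saponification; cold, mild acidification keeps the acetal, and the acid is used without storage.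

Step 9
Reactants: 10 methyl (3S,6R)-3-(1,3-dioxolan-2-yl)-6-hydroxy-3-{[(4-methoxybenzyl)oxy]methyl}cyclohex-1-ene-1-carboxylate; 12 4,4-dimethoxybutanoic acid
Product: 13 methyl (3S,6R)-6-[(4,4-dimethoxybutanoyl)oxy]-3-(1,3-dioxolan-2-yl)-3-{[(4-methoxybenzyl)oxy]methyl}cyclohex-1-ene-1-carboxylate
Conditions: DCC, 4-(dimethylamino)pyridine (cat.), CH2Cl2, 0 °C to rt
Reagents that add atoms: none
Why: Steglich esterification of a secondary allylic alcohol under neutral conditions that spare both acetals.

Step 10
Reactants: 13 methyl (3S,6R)-6-[(4,4-dimethoxybutanoyl)oxy]-3-(1,3-dioxolan-2-yl)-3-{[(4-methoxybenzyl)oxy]methyl}cyclohex-1-ene-1-carboxylate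
Product: 16 2-[6-(1,3-dioxolan-2-yl)-2-(methoxycarbonyl)-6-{[(4-methoxybenzyl)oxy]methyl}cyclohex-2-en-1-yl]-4,4-dimethoxybutanoic acid with C5/C6/C10 as in 39, via (Z)-silyl ketene acetal 14 (not isolated), via trimethylsilyl ester 15 (not isolated)
Conditions: LiN(iPr)2, THF/DMPU (4:1), −78 °C; Me3SiCl; then 60 °C; aq. NH4Cl
Reagents that add atoms: none
Why: Ireland–Claisen rearrangement; the shift is suprafacial, so C5–C6 forms on the face that carried the C3 oxygen, cis to C20. The (Z)-ketene acetal formed in THF/DMPU reacts through the boat-like array usual for cyclohexenyl esters, with C8 turned outward and H6 toward C10, which is the natural C6 configuration. The C3 oxygen leaves as the C7 carboxylate.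

Step 11
Reactants: 16 the C3=C4 enoate acid of step 10
Product: 17 2-[2-(1,3-dioxolan-2-yl)-6-(methoxycarbonyl)-2-{[(4-methoxybenzyl)oxy]methyl}cyclohexyl]-4,4-dimethoxybutanoic acid (mixture of C4 epimers)
Conditions: Mg, MeOH, rt; aq. NH4Cl
Reagents that add atoms: none
Why: Dissolving-metal conjugate reduction of an α,β-unsaturated ester; C6 is safe because it is α to a carboxylate, and the C4 configuration is irrelevant because it is erased in step 12.

Step 12
Reactants: 17 the saturated acid ester of step 11
Product: 19 methyl 2-[2-(1,3-dioxolan-2-yl)-6-(methoxycarbonyl)-6-methyl-2-{[(4-methoxybenzyl)oxy]methyl}cyclohexyl]-4,4-dimethoxybutanoate with C4/C5/C6/C10 as in 39, via methylated acid 18 (not isolated)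
Conditions: LiN(iPr)2 (2.2 equiv), THF/DMPU, −78 to −40 °C; MeI, −78 to 0 °C; then Me3SiCHN2, PhMe/MeOH, 0 °C
Reagents that add atoms: iodomethane, CI; trimethylsilyldiazomethane, C[Si](C)(C)C=[N+]=[N-]
Why: Alkylation of a carboxylate/ester-enolate dianion: with two equivalents of base at low temperature the carboxylate is not deprotonated a second time, so only C4–H is removed. Iodomethane enters trans to the C5 side chain and anti to the axial C20 acetal, which makes C18 equatorial and C19 axial; the acid is then esterified.

Step 13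
Reactants: 19 the diester of step 12
Product: 20 methyl 2-[2-(1,3-dioxolan-2-yl)-2-(hydroxymethyl)-6-(methoxycarbonyl)-6-methylcyclohexyl]-4,4-dimethoxybutanoate
Conditions: DDQ, CH2Cl2/pH 7 buffer, 0 °C
Reagents that add atoms: none
Why: Oxidative removal of the 4-methoxybenzyl ether; the buffer protects the acetals, and the alcohol is taken on at once to forestall lactonisation onto C7.

Step 14
Reactants: 20 the C9 alcohol of step 13
Product: 21 methyl 2-[2-(1,3-dioxolan-2-yl)-2-formyl-6-(methoxycarbonyl)-6-methylcyclohexyl]-4,4-dimethoxybutanoate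
Conditions: Dess–Martin periodinane, NaHCO3, CH2Cl2, rt
Reagents that add atoms: none
Why: Mild oxidation of a neopentyl alcohol to a non-enolisable aldehyde.

Step 15
Reactants: 21 the C9 aldehyde of step 14
Product: 22 methyl 2-[2-(1,3-dioxolan-2-yl)-2-ethynyl-6-(methoxycarbonyl)-6-methylcyclohexyl]-4,4-dimethoxybutanoate
Conditions: dimethyl (1-diazo-2-oxopropyl)phosphonate, K2CO3, MeOH, 0 °C to rt
Reagents that add atoms: dimethyl (1-diazo-2-oxopropyl)phosphonate, COP(=O)(OC)C(=[N+]=[N-])C(C)=O
Why: Ohira–Bestmann homologation adds C11; the aldehyde has no α-hydrogen and the mild carbonate base leaves the ester stereocentre at C6 alone.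

Step 16
Reactants: 23 ethynylmagnesium bromide; 24 benzylchlorodimethylsilane
Product: 25 benzyl(ethynyl)dimethylsilane
Conditions: THF, 0 °C to rt
Reagents that add atoms: none
Why: Substitution at silicon by an alkynyl Grignard reagent.

Step 17
Reactants: 25 benzyl(ethynyl)dimethylsilane; 26 (Z)-1,2-dichloroethene
Product: 27 (Z)-benzyl(4-chlorobut-3-en-1-yn-1-yl)dimethylsilane
Conditions: Pd(PPh3)4 (5 mol %), CuI (10 mol %), n-BuNH2, Et2O, rt; 26 in fivefold excess
Reagents that add atoms: none
Why: Sonogashira monocoupling of cis-dichloroethene with retention of the alkene geometry; the excess dihalide prevents double coupling.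

Step 18
Reactants: 22 the alkyne of step 15; 27 (Z)-benzyl(4-chlorobut-3-en-1-yn-1-yl)dimethylsilane
Product: 30 methyl 2-[2-[(1E,3Z)-6-(benzyldimethylsilyl)hexa-1,3-dien-5-yn-1-yl]-2-(1,3-dioxolan-2-yl)-6-(methoxycarbonyl)-6-methylcyclohexyl]-4,4-dimethoxybutanoate, via alkenylzirconocene 28 (not isolated), via alkenylzinc chloride 29 (not isolated)
Conditions: Cp2Zr(H)Cl, THF, rt; ZnCl2, 0 °C; then 27, Pd(PPh3)4 (5 mol %), rt to 40 °C
Reagents that add atoms: none
Why: Syn hydrozirconation puts zirconium on C11 and fixes the (9E) geometry. Transmetalation to zinc and Negishi coupling with the activated vinyl chloride proceed with retention at both alkenes, so the (12Z) geometry of 27 is kept.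

Step 19
Reactants: 30 the dienyne dimethyl acetal of step 18
Product: 31 methyl 2-[2-[(1E,3Z)-6-(benzyldimethylsilyl)hexa-1,3-dien-5-yn-1-yl]-2-(1,3-dioxolan-2-yl)-6-(methoxycarbonyl)-6-methylcyclohexyl]-4-oxobutanoate
Conditions: pyridinium p-toluenesulfonate (20 mol %), acetone/H2O (10:1), 40 °C
Reagents that add atoms: water, O
Why: Selective acetal hydrolysis: the open-chain dimethyl acetal is cleaved much faster than the neopentyl cyclic acetal at C20.

Step 20
Reactants: 31 the aldehyde of step 19
Product: 33 methyl 2-[2-[(1E,3Z)-6-(benzyldimethylsilyl)hexa-1,3-dien-5-yn-1-yl]-2-(1,3-dioxolan-2-yl)-6-(methoxycarbonyl)-6-methylcyclohexyl]-3-formylbut-3-enoate, via Mannich base 32 (not isolated)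
Conditions: [CH2=NMe2]I, Et3N, CH2Cl2, rt; used at once
Reagents that add atoms: N,N-dimethylmethyleneiminium iodide, C=[N+](C)C.[I-]
Why: Mannich reaction with Eschenmoser's salt followed by β-elimination of dimethylamine adds C14. Short exposure to the weak amine base and immediate use limit enolisation at C6 and polymerisation of the acrolein.

Step 21
Reactants: 33 the (9E,12Z)-trienal of step 20
Product: 34 tricyclic 11-ene with the C8 formyl group and the C13 (benzyldimethylsilyl)ethynyl group cis to it, dimethyl 7,19-diester, C20 dioxolane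
Conditions: PhMe (0.005 M), 2,6-di-tert-butyl-4-methylphenol (cat.), 130 °C, sealed tube
Reagents that add atoms: none
Why: Thermal, concerted and suprafacial [4+2] cycloaddition; the known type is the type 1 intramolecular Diels–Alder reaction of a 1,3,8-nonatriene with the activating group on the inner dienophile carbon. Ring C closes as the new cyclohexene through both bonds (C8–C9 and C13–C14); ring B closes as the five-membered tether ring C5–C6–C8–C9–C10 through the C8–C9 bond alone. C13 follows from the (12Z) geometry: the alkynyl group is the inside substituent, so it ends cis to H9 and to the formyl carbon; a rod-like alkyne tolerates this position and has no hydrogen for a 1,5-shift. C8 follows from the tether-endo, formyl-exo array that 2-substituted acroleins prefer; it alone avoids a second trans fusion on the cyclopentane, so H9 and C15 end cis. C9 follows from the diene face: in the ground state H6 sits between the axial C19 ester and the C20 acetal and C8 already lies next to C9, and in the tether-endo array only the face that points H6, not the C7 ester, at C11–C12 is open, which is the face cis to C20. The trans-diequatorial arms on the ring A chair allow no other folding. The selectivity needed is formyl-exo, tether-endo addition on one diene face; it is secured by the 2-substituent of the acrolein, the ring A anchoring and the C6 configuration from step 10.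

Step 22
Reactants: 34 the tricyclic ynal of step 21
Product: 35 tetracyclic 15β-triethylsilyl ether with (E)-17-(benzyldimethylsilyl)-16-ene and 11-ene, dimethyl 7,19-diester, C20 dioxolane
Conditions: Ni(cod)2 (20 mol %), PBu3 (40 mol %), Et3SiH (5 equiv), THF, 45 °C
Reagents that add atoms: triethylsilane, CC[SiH](CC)CC
Why: Nickel-catalysed reductive aldehyde–alkyne cyclisation: zerovalent nickel couples C15 and C16 in an oxanickelacycle, the silane cleaves Ni–O, and C17–H forms by reductive elimination, so C15 and H add cis and silicon ends trans to C15. The tether allows only the five-membered ring. The oxygen should sit endo (15β), with C15=O eclipsing C8–C9 beneath the 11-ene, because the exo sector is occupied by the cis C7 ester.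

Step 23
Reactants: 35 the 11-ene of step 22
Product: 36 11,12-dihydro derivative of 35
Conditions: 2-nitrobenzenesulfonylhydrazide, Et3N, CH2Cl2, rt
Reagents that add atoms: none
Why: Diimide reduces the cis-disubstituted C11=C12 bond and leaves the trisubstituted vinylsilane; no stereocentre is created.

Step 24
Reactants: 36 the silyl ether of step 23
Product: 37 dimethyl ester 20-ethylene acetal of 39 (15β-hydroxy-16-ene with the C7 and C19 methyl esters and C20 as 1,3-dioxolan-2-yl)
Conditions: Bu4NF (5 equiv), THF, rt to 45 °C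
Reagents that add atoms: none
Why: Fluoride cleaves the triethylsilyl ether. It also removes the benzyldimethylsilyl group: the benzyl group is lost first, and the activated vinylsilane is then protodesilylated to the 16-methylene. The 15β-alkoxide cannot reach the C7 ester.

Step 25
Reactants: 37 dimethyl ester 20-ethylene acetal of 39
Product: 38 20-ethylene acetal of 39 (7,19-diacid)
Conditions: n-PrSLi (from n-PrSH and n-BuLi), HMPA, rt to 45 °C; 1 M HCl to pH 3, 0 °C
Reagents that add atoms: none
Why: Thiolate demethylation by SN2 attack at the ester methyl groups, unaffected by the hindrance at C19 and too weakly basic to epimerise C6; the acetal and the allylic alcohol are inert.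

Step 26
Reactants: 38 20-ethylene acetal of 39
Product: 39 target gibberellin (15β-hydroxy-16-ene 7,19-diacid with the C20 aldehyde)
Conditions: 1 M HCl, THF, 40 °C
Reagents that add atoms: water, O
Why: Acetal hydrolysis, assisted by the neighbouring axial C19 acid; dilute acid at mild temperature should spare the allylic alcohol. The product may equilibrate with its 19,20-lactol.

## Compound list

1 | 2-methylenepropane-1,3-diol | C=C(CO)CO | starting material
2 | 2-{[(4-methoxybenzyl)oxy]methyl}prop-2-en-1-ol | C=C(CO)COCc1ccc(OC)cc1 | intermediate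
3 | 2-{[(4-methoxybenzyl)oxy]methyl}prop-2-enal | C=C(C=O)COCc1ccc(OC)cc1 | intermediate
4 | (E)-3-(tert-butyldimethylsilyloxy)-N,N-dimethylbuta-1,3-dien-1-amine | CN(C)/C=C/C(=C)O[Si](C)(C)C(C)(C)C | starting material
5 | endo cycloadduct: 4-(tert-butyldimethylsilyloxy)-6-(dimethylamino)-1-{[(4-methoxybenzyl)oxy]methyl}cyclohex-4-ene-1-carbaldehyde (amine cis to formyl) | COc1ccc(COC[C@]2(C=O)CCC(O[Si](C)(C)C(C)(C)C)=C[C@H]2N(C)C)cc1 | intermediate
6 | (S)-1-{[(4-methoxybenzyl)oxy]methyl}-4-oxocyclohex-2-ene-1-carbaldehyde | COc1ccc(COC[C@]2(C=O)CCC(=O)C=C2)cc1 | intermediate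
7 | (S)-4-(1,3-dioxolan-2-yl)-4-{[(4-methoxybenzyl)oxy]methyl}cyclohex-2-en-1-one | COc1ccc(COC[C@]2(C3OCCO3)CCC(=O)C=C2)cc1 | intermediate
8 | (S)-4-(1,3-dioxolan-2-yl)-2-iodo-4-{[(4-methoxybenzyl)oxy]methyl}cyclohex-2-en-1-one | COc1ccc(COC[C@]2(C3OCCO3)CCC(=O)C(I)=C2)cc1 | intermediate
9 | (1R,4S)-4-(1,3-dioxolan-2-yl)-2-iodo-4-{[(4-methoxybenzyl)oxy]methyl}cyclohex-2-en-1-ol (hydroxyl cis to dioxolanyl) | COc1ccc(COC[C@]2(C3OCCO3)CC[C@@H](O)C(I)=C2)cc1 | intermediate
10 | methyl (3S,6R)-3-(1,3-dioxolan-2-yl)-6-hydroxy-3-{[(4-methoxybenzyl)oxy]methyl}cyclohex-1-ene-1-carboxylate | COc1ccc(COC[C@]2(C3OCCO3)CC[C@@H](O)C(C(=O)OC)=C2)cc1 | intermediate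
11 | methyl 4,4-dimethoxybutanoate | COC(OC)CCC(=O)OC | starting material
12 | 4,4-dimethoxybutanoic acid | COC(OC)CCC(=O)O | intermediate
13 | methyl (3S,6R)-6-[(4,4-dimethoxybutanoyl)oxy]-3-(1,3-dioxolan-2-yl)-3-{[(4-methoxybenzyl)oxy]methyl}cyclohex-1-ene-1-carboxylate | COc1ccc(COC[C@]2(C3OCCO3)CC[C@@H](OC(=O)CCC(OC)OC)C(C(=O)OC)=C2)cc1 | intermediate
14 | (Z)-trimethylsilyl ketene acetal of 13 (C8 cis to the silyloxy group) | COc1ccc(COC[C@]2(C3OCCO3)CC[C@@H](O/C(=C/CC(OC)OC)O[Si](C)(C)C)C(C(=O)OC)=C2)cc1 | intermediate
15 | trimethylsilyl ester of 16 | COc1ccc(COC[C@]2(C3OCCO3)CCC=C(C(=O)OC)[C@H]2[C@H](C(=O)O[Si](C)(C)C)CC(OC)OC)cc1 | intermediate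
16 | 2-[6-(1,3-dioxolan-2-yl)-2-(methoxycarbonyl)-6-{[(4-methoxybenzyl)oxy]methyl}cyclohex-2-en-1-yl]-4,4-dimethoxybutanoic acid; C6 arm cis to dioxolanyl; C5/C6/C10 as in 39 | COc1ccc(COC[C@]2(C3OCCO3)CCC=C(C(=O)OC)[C@H]2[C@H](C(=O)O)CC(OC)OC)cc1 | intermediate
17 | 2-[2-(1,3-dioxolan-2-yl)-6-(methoxycarbonyl)-2-{[(4-methoxybenzyl)oxy]methyl}cyclohexyl]-4,4-dimethoxybutanoic acid; C4 epimers; C5/C6/C10 as in 39 | COc1ccc(COC[C@]2(C3OCCO3)CCCC(C(=O)OC)[C@H]2[C@H](C(=O)O)CC(OC)OC)cc1 | intermediate
18 | C4-methylated acid: as 19 with free C7 acid | COc1ccc(COC[C@]2(C3OCCO3)CCC[C@@](C)(C(=O)OC)[C@H]2[C@H](C(=O)O)CC(OC)OC)cc1 | intermediate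
19 | methyl 2-[2-(1,3-dioxolan-2-yl)-6-(methoxycarbonyl)-6-methyl-2-{[(4-methoxybenzyl)oxy]methyl}cyclohexyl]-4,4-dimethoxybutanoate; C19 ester cis to dioxolanyl and to the C6 arm; C4/C5/C6/C10 as in 39 | COc1ccc(COC[C@]2(C3OCCO3)CCC[C@@](C)(C(=O)OC)[C@H]2[C@H](C(=O)OC)CC(OC)OC)cc1 | intermediate
20 | C9 alcohol: 19 with CH2OH in place of the ether arm | OC[C@]1(C2OCCO2)CCC[C@@](C)(C(=O)OC)[C@H]1[C@H](C(=O)OC)CC(OC)OC | intermediate
21 | C9 aldehyde: 20 oxidised to the formyl compound | O=C[C@]1(C2OCCO2)CCC[C@@](C)(C(=O)OC)[C@H]1[C@H](C(=O)OC)CC(OC)OC | intermediate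
22 | C9≡C11 alkyne: 21 homologated to the ethynyl compound | C#C[C@]1(C2OCCO2)CCC[C@@](C)(C(=O)OC)[C@H]1[C@H](C(=O)OC)CC(OC)OC | intermediate
23 | ethynylmagnesium bromide | C#C[Mg]Br | starting material
24 | benzylchlorodimethylsilane | C[Si](C)(Cl)Cc1ccccc1 | starting material
25 | benzyl(ethynyl)dimethylsilane | C#C[Si](C)(C)Cc1ccccc1 | intermediate
26 | (Z)-1,2-dichloroethene | Cl/C=C\Cl | starting material
27 | (Z)-benzyl(4-chlorobut-3-en-1-yn-1-yl)dimethylsilane | Cl/C=C\C#C[Si](C)(C)Cc1ccccc1 | intermediate
28 | (E)-alkenylzirconocene chloride from 22 (zirconium on C11) | Cl[Zr](/C=C/[C@]1(C2OCCO2)CCC[C@@](C)(C(=O)OC)[C@H]1[C@H](C(=O)OC)CC(OC)OC)(C1C=CC=C1)C1C=CC=C1 | intermediate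
29 | (E)-alkenylzinc chloride from 28 | Cl[Zn]/C=C/[C@]1(C2OCCO2)CCC[C@@](C)(C(=O)OC)[C@H]1[C@H](C(=O)OC)CC(OC)OC | intermediate
30 | (9E,12Z)-dienyne dimethyl acetal: ring A with the (1E,3Z)-6-(benzyldimethylsilyl)hexa-1,3-dien-5-ynyl group on C10 | C[Si](C)(Cc1ccccc1)C#C/C=C\C=C\[C@]1(C2OCCO2)CCC[C@@](C)(C(=O)OC)[C@H]1[C@H](C(=O)OC)CC(OC)OC | intermediate
31 | (9E,12Z)-dienyne aldehyde (C15 formyl, C8 methylene) | C[Si](C)(Cc1ccccc1)C#C/C=C\C=C\[C@]1(C2OCCO2)CCC[C@@](C)(C(=O)OC)[C@H]1[C@H](C(=O)OC)CC=O | intermediate
32 | Mannich base: 31 with CH2NMe2 on C8 (C8 epimers) | C[Si](C)(Cc1ccccc1)C#C/C=C\C=C\[C@]1(C2OCCO2)CCC[C@@](C)(C(=O)OC)[C@H]1[C@H](C(=O)OC)C(CN(C)C)C=O | intermediate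
33 | Diels–Alder precursor: ring A with the (9E,12Z)-dienyne on C10 and the CH(CO2Me)C(=CH2)CHO arm on C5 | C[Si](C)(Cc1ccccc1)C#C/C=C\C=C\[C@]1(C2OCCO2)CCC[C@@](C)(C(=O)OC)[C@H]1[C@H](C(=O)OC)C(=C)C=O | intermediate
34 | tricyclic 11-ene; C8 formyl; C13 (benzyldimethylsilyl)ethynyl cis to it; H9 cis to C15 | C[Si](C)(Cc1ccccc1)C#C[C@@H]2C=C[C@H]3[C@]4(C5OCCO5)CCC[C@@](C)(C(=O)OC)[C@H]4[C@H](C(=O)OC)[C@]3(C2)C=O | intermediate
35 | tetracyclic 15β-triethylsilyl ether; (E)-17-(benzyldimethylsilyl)-16-ene; 11-ene | C[Si](C)(Cc1ccccc1)/C=C2\[C@@H]3C=C[C@H]4[C@]5(C6OCCO6)CCC[C@@](C)(C(=O)OC)[C@H]5[C@H](C(=O)OC)[C@]4(C3)[C@@H]2O[Si](CC)(CC)CC | intermediate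
36 | 11,12-dihydro-35 | C[Si](C)(Cc1ccccc1)/C=C2\[C@@H]3CC[C@H]4[C@]5(C6OCCO6)CCC[C@@](C)(C(=O)OC)[C@H]5[C@H](C(=O)OC)[C@]4(C3)[C@@H]2O[Si](CC)(CC)CC | intermediate
37 | dimethyl ester 20-ethylene acetal of 39: 15β-hydroxy-16-ene with the C7 and C19 methyl esters and C20 as 1,3-dioxolan-2-yl | C=C1[C@@H]2CC[C@H]3[C@]4(C5OCCO5)CCC[C@@](C)(C(=O)OC)[C@H]4[C@H](C(=O)OC)[C@]3(C2)[C@@H]1O | intermediate
38 | 20-ethylene acetal of 39: 15β-hydroxy-16-ene 7,19-diacid with C20 as 1,3-dioxolan-2-yl | C=C1[C@@H]2CC[C@H]3[C@]4(C5OCCO5)CCC[C@@](C)(C(=O)O)[C@H]4[C@H](C(=O)O)[C@]3(C2)[C@@H]1O | intermediate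
39 | target gibberellin (number 65 of the gibberellin A series): 15β-hydroxy-16-ene 7,19-diacid with the C20 aldehyde | C=C1[C@@H]2CC[C@H]3[C@]4(C=O)CCC[C@@](C)(C(=O)O)[C@H]4[C@H](C(=O)O)[C@]3(C2)[C@@H]1O | target

## Step count and risks

Total: 26 steps. Longest linear sequence: 23 steps (steps 1–7, 9–15 and 18–26, from 1). Steps 8, 16 and 17 are side branches.

**Step 21 (key step).** The (12Z)-alkynyl terminus lowers the share of the s-cis diene, so cycloaddition may be outrun by polymerisation of the acrolein at the temperature required. The tether-exo mode may also intrude and give the trans fusion of rings B and C. Fallback, from 33 back to 34: the cycloaddition is run as a cationic Diels–Alder reaction of the acrolein acetal. The aldehyde of 33 is converted with trimethyl orthoformate, methanol and CeCl3·7H2O into the dimethyl acetal of 33, F10. A catalytic amount of trifluoromethanesulfonic acid in CH2Cl2 at −78 °C ionises it to a 2-substituted 1-methoxyallyl cation, which adds to the diene stepwise and far below the thermal temperature, giving the dimethyl acetal of 34, F11. Selective hydrolysis under the conditions of step 19 returns 34.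

**Step 22.** The aldehyde oxygen may take the exo position in the nickelacycle, giving the 15α epimer; the neopentyl aldehyde may also react slowly. Fallback, from 34 back to 37: C15 is set by hydride instead. If the cyclisation delivers the 15α-triethylsilyl ether F12, it is reduced with diimide to the 11,12-dihydro compound F13. HF·pyridine in THF gives the 15α-alcohol F14, kept neutral so that it does not lactonise onto C7. Dess–Martin periodinane gives the 16-en-15-one F15. NaBH4 with CeCl3·7H2O in methanol at −78 °C delivers hydride from the exo face of the bicyclo[3.2.1]octanone and gives the 15β-alcohol F16. Bu4NF as in step 24 converts F16 into 37.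

**Step 26.** Under aqueous acid the exocyclic alkene may be protonated at C17 and the cation quenched by hydride shift from C15 or by allylic transposition, so the 15-ol/16-ene unit may be lost before the hindered neopentyl acetal opens. Fallback, from 38 back to 39: the alcohol is acylated so that the carbinol carbon no longer supports the shift. Ac2O with pyridine and 4-(dimethylamino)pyridine, followed by aqueous work-up to hydrolyse mixed anhydrides, gives the 15-acetate of 38, F17. Acid hydrolysis as in step 26 then gives the 15-acetate of 39, F18. K2CO3 in methanol at rt removes the acetate and returns 39; the aldehyde is not enolisable and C6 is shielded as the α-carbon of a carboxylate.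

**Step 10.** Incomplete (Z)-selectivity in the enolisation, or leakage through the chair-like array, would give the C6 epimer; the later steps cannot correct it and the key step depends on it. Fallback, from 13 back to 19: C6 is set by enolate protonation instead of by the rearrangement. The C6-epimeric acid F6 is carried through the conditions of steps 11 and 12 to the reduced acid F7 and the C6-epimeric diester F8. In F8 only the C7 ester is enolisable; LiN(iPr)2 at −78 °C gives the lithium ester enolate F9. With H5 in the enolate plane, kinetic protonation by acetic acid from the face away from the more crowded C10 side should give 19, and unchanged F8 is recycled.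

**Step 3.** The ether oxygen of 3 may compete for the hydrogen-bond donor and lower the enantioselectivity below what step 6 can absorb. Fallback, from 3 and 4 back to 9: resolution by the reagent-controlled reduction. The uncatalysed cycloaddition gives the racemic cycloadduct F1, and HF gives racemic aldehyde F2. The conditions of steps 4 and 5 give racemic acetal F3 and racemic iodoenone F4. Reduction under the conditions of step 6 turns the two enantiomers of F4 into the diastereomers 9 and the (1R,4R)-alcohol F5, which are separated by chromatography; 9 continues.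

## Further compounds

F1 | step 3 | racemic cycloadduct (racemic 5) | COc1ccc(COCC2(C=O)CCC(O[Si](C)(C)C(C)(C)C)=CC2N(C)C)cc1
F2 | step 3 | racemic 1-{[(4-methoxybenzyl)oxy]methyl}-4-oxocyclohex-2-ene-1-carbaldehyde | COc1ccc(COCC2(C=O)CCC(=O)C=C2)cc1
F3 | step 3 | racemic 4-(1,3-dioxolan-2-yl)-4-{[(4-methoxybenzyl)oxy]methyl}cyclohex-2-en-1-one | COc1ccc(COCC2(C3OCCO3)CCC(=O)C=C2)cc1
F4 | step 3 | racemic 4-(1,3-dioxolan-2-yl)-2-iodo-4-{[(4-methoxybenzyl)oxy]methyl}cyclohex-2-en-1-one | COc1ccc(COCC2(C3OCCO3)CCC(=O)C(I)=C2)cc1
F5 | step 3 | (1R,4R)-4-(1,3-dioxolan-2-yl)-2-iodo-4-{[(4-methoxybenzyl)oxy]methyl}cyclohex-2-en-1-ol | COc1ccc(COC[C@@]2(C3OCCO3)CC[C@@H](O)C(I)=C2)cc1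
F6 | step 10 | C6 epimer of 16 | COc1ccc(COC[C@]2(C3OCCO3)CCC=C(C(=O)OC)[C@H]2[C@@H](C(=O)O)CC(OC)OC)cc1
F7 | step 10 | C6 epimer of 17 | COc1ccc(COC[C@]2(C3OCCO3)CCCC(C(=O)OC)[C@H]2[C@@H](C(=O)O)CC(OC)OC)cc1
F8 | step 10 | C6 epimer of 19 | COc1ccc(COC[C@]2(C3OCCO3)CCC[C@@](C)(C(=O)OC)[C@H]2[C@@H](C(=O)OC)CC(OC)OC)cc1
F9 | step 10 | lithium ester enolate of 19 at C6 | COc1ccc(COC[C@]2(C3OCCO3)CCC[C@@](C)(C(=O)OC)[C@H]2C(CC(OC)OC)=C(OC)O[Li])cc1
F10 | step 21 | dimethyl acetal of 33 | C[Si](C)(Cc1ccccc1)C#C/C=C\C=C\[C@]1(C2OCCO2)CCC[C@@](C)(C(=O)OC)[C@H]1[C@H](C(=O)OC)C(=C)C(OC)OC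
F11 | step 21 | dimethyl acetal of 34 | C[Si](C)(Cc1ccccc1)C#C[C@@H]2C=C[C@H]3[C@]4(C5OCCO5)CCC[C@@](C)(C(=O)OC)[C@H]4[C@H](C(=O)OC)[C@]3(C2)C(OC)OC
F12 | step 22 | 15α epimer of 35 | C[Si](C)(Cc1ccccc1)/C=C2\[C@@H]3C=C[C@H]4[C@]5(C6OCCO6)CCC[C@@](C)(C(=O)OC)[C@H]5[C@H](C(=O)OC)[C@]4(C3)[C@H]2O[Si](CC)(CC)CC
F13 | step 22 | 15α epimer of 36 | C[Si](C)(Cc1ccccc1)/C=C2\[C@@H]3CC[C@H]4[C@]5(C6OCCO6)CCC[C@@](C)(C(=O)OC)[C@H]5[C@H](C(=O)OC)[C@]4(C3)[C@H]2O[Si](CC)(CC)CC
F14 | step 22 | 15α-alcohol with (E)-17-(benzyldimethylsilyl)-16-ene | C[Si](C)(Cc1ccccc1)/C=C2\[C@@H]3CC[C@H]4[C@]5(C6OCCO6)CCC[C@@](C)(C(=O)OC)[C@H]5[C@H](C(=O)OC)[C@]4(C3)[C@H]2O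
F15 | step 22 | 17-(benzyldimethylsilyl)-16-en-15-one | C[Si](C)(Cc1ccccc1)/C=C2\[C@@H]3CC[C@H]4[C@]5(C6OCCO6)CCC[C@@](C)(C(=O)OC)[C@H]5[C@H](C(=O)OC)[C@]4(C3)C2=O
F16 | step 22 | 15β-alcohol with (E)-17-(benzyldimethylsilyl)-16-ene | C[Si](C)(Cc1ccccc1)/C=C2\[C@@H]3CC[C@H]4[C@]5(C6OCCO6)CCC[C@@](C)(C(=O)OC)[C@H]5[C@H](C(=O)OC)[C@]4(C3)[C@@H]2O
F17 | step 26 | 15-O-acetyl derivative of 38 | C=C1[C@@H]2CC[C@H]3[C@]4(C5OCCO5)CCC[C@@](C)(C(=O)O)[C@H]4[C@H](C(=O)O)[C@]3(C2)[C@@H]1OC(C)=O
F18 | step 26 | 15-O-acetyl derivative of 39 | C=C1[C@@H]2CC[C@H]3[C@]4(C=O)CCC[C@@](C)(C(=O)O)[C@H]4[C@H](C(=O)O)[C@]3(C2)[C@@H]1OC(C)=O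
A1 | alternative 1 | tetracycle with the N-benzyl 19,20-imide bridging ring A | C=C1[C@@H]2CC[C@H]3[C@]4(C(=O)N(Cc6ccccc6)C5=O)CCC[C@]5(C)[C@H]4[C@H](COCOC)[C@]3(C2)[C@@H]1O[Si](C)(C)C(C)(C)C
A2 | alternative 1 | tricyclic 19,20-imide lacking C1 to C3 | C=C1[C@@H]2CC[C@H]3C4C(=O)N(Cc5ccccc5)C(=O)C(C)[C@H]4[C@H](COCOC)[C@]3(C2)[C@@H]1O[Si](C)(C)C(C)(C)C
A3 | alternative 2 | tetracyclic 6-ketone with the 16-methylene | C=C1[C@@H]2CC[C@H]3[C@]4(COCOC)CCC[C@@](C)(C(=O)OC)[C@H]4C(=O)[C@]3(C2)C1
A4 | alternative 2 | bis(cyclohexenyl) ketone with the allylsilane on C13 | COCOCC1=C(C(=O)C2=CCC[C@@H](C(=C)C[Si](C)(C)C)C2)[C@](C)(C(=O)OC)CCC1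
A5 | alternative 3 | crossed photoadduct with the C6–C20 cyclobutane bond | C=C1[C@@H]2CC[C@H]3[C@]4([C@@H]5OC(C)(C)OC6=O)CCC[C@@](C)(C(=O)OCC[Si](C)(C)C)[C@H]4[C@]56[C@]3(C2)[C@@H]1O[Si](C)(C)C(C)(C)C
A6 | alternative 3 | dioxinone tethered through C8–C9 to the ring A alkene | C=C1[C@@H]2CC[C@@H](C3=C[C@](C)(C(=O)OCC[Si](C)(C)C)CCC3)[C@@](C4=COC(C)(C)OC4=O)(C2)[C@@H]1O[Si](C)(C)C(C)(C)C
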